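**Plan**

1. Numbering (drimane): ring A = C1–C5 and C10, ring B = C5–C10, C11 = the OCH2 carbon on C9, C12 = the exocyclic CH2 on C8. Retrosynthetic cuts, in order: the O–C11 aryl ether; the ring-B diene back to a C8 ketone and a C11 ester (β-keto ester); C1–C2 and C9–C10 together; then C2–C3, C8–C9, C7–C8 and C4–C5 of the open chain.
2. Enabling feature: C2 is α to the C3 carbonyl and C1 is a CH2 on the quaternary C10 shared by both rings. A C10(CH3)=C1H2 isopropenyl group can therefore attack an electrophilic α-keto carbon (C2, a diazoketone carbon), and the tertiary C10 cation that results is taken by C9, which lies between the C8 ketone and the C11 ester.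
3. Forward: the chain is joined C4–C5 (allylic alkylation), C7–C8 (hydroformylation), C8–C9 (Roskamp), C2–C3 (diazoketone). Ring A closes first and ring B second in one operation. The 3-hydroxyl and the ring-B diene are then set and the coumarin is attached last.
4. Stereochemistry: C5 from iridium-catalysed asymmetric allylic alkylation; C10 and the trans ring fusion from C5 in the bicyclisation; C9 by face-selective protonation anti to the C10 methyl group; C3 by hydride delivery to the less hindered face of the 3-ketone.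

Key step: step 10

Remark: the phosphoramidite antipode in step 5 is taken to be the one that gives the 3R ester 8; all later stereocentres follow from this centre.

**Route**

Step 1
Reactants: 1 methacrolein; 2 triethyl phosphonoacetate
Product: 3 ethyl (2E)-4-methylpenta-2,4-dienoate
Conditions: NaH, THF, 0 °C → rt
Reagents that add atoms: none
Why: Horner–Wadsworth–Emmons olefination of the enal with the stabilised phosphonate anion should give the E-dienoate.

Step 2
Reactants: 3 ethyl (2E)-4-methylpenta-2,4-dienoate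
Product: 4 (2E)-4-methylpenta-2,4-dien-1-ol
Conditions: iBu2AlH (2.2 equiv), CH2Cl2, −78 → 0 °C; aq. potassium sodium tartrate
Reagents that add atoms: none
Why: 1,2-reduction of the conjugated ester by the aluminium hydride gives the allylic alcohol and leaves the diene untouched.

Step 3
Reactants: 4 (2E)-4-methylpenta-2,4-dien-1-ol
Product: 5 methyl (2E)-4-methylpenta-2,4-dien-1-yl carbonate
Conditions: ClCO2Me, pyridine, CH2Cl2, 0 °C
Reagents that add atoms: methyl chloroformate, COC(=O)Cl
Why: O-acylation of the primary alcohol gives the allylic carbonate that serves as the leaving group in the allylic substitution.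

Step 4
Reactants: 6 tert-butyl 2-methylpropanoate
Product: 7 [(1-tert-butoxy-2-methylprop-1-en-1-yl)oxy]trimethylsilane
Conditions: LiN(iPr)2, THF, −78 °C; Me3SiCl, −78 °C → rt; distillation
Reagents that add atoms: chlorotrimethylsilane, C[Si](C)(C)Cl
Why: ester enolisation and O-silylation give the silyl ketene acetal, which has no double-bond geometry to control because the enolate carbon carries two methyl groups.

Step 5
Reactants: 5 methyl (2E)-4-methylpenta-2,4-dien-1-yl carbonate; 7 [(1-tert-butoxy-2-methylprop-1-en-1-yl)oxy]trimethylsilane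
Product: 8 tert-butyl (3R)-2,2-dimethyl-3-(prop-1-en-2-yl)pent-4-enoate
Conditions: [Ir(cod)Cl]2 (2 mol%), binaphthol-derived bis(1-phenylethyl)amine phosphoramidite (4 mol%, single enantiomer), n-PrNH2 (activation), CsF (cat.), THF, rt
Reagents that add atoms: none
Why: iridium-catalysed asymmetric allylic alkylation (Tsuji–Trost type) of a silyl ketene acetal, in which the cyclometalated iridium–phosphoramidite allyl complex should be attacked at the allyl terminus that bears the isopropenyl group (branched selectivity), forming the C4–C5 bond and setting C5 under ligand control.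

Step 6
Reactants: 8 tert-butyl (3R)-2,2-dimethyl-3-(prop-1-en-2-yl)pent-4-enoate
Product: 9 tert-butyl (3R)-2,2-dimethyl-6-oxo-3-(prop-1-en-2-yl)hexanoate
Conditions: Rh(acac)(CO)2 (1 mol%), Xantphos (2 mol%), CO/H2 (1:1, 10 bar), toluene, 60 °C
Reagents that add atoms: carbon monoxide, [C-]#[O+]
Why: rhodium-catalysed hydroformylation with a wide-bite-angle diphosphine should be linear-selective and should take the monosubstituted vinyl group in preference to the 1,1-disubstituted isopropenyl group, which adds C8 without touching the stereocentre.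

Step 7
Reactants: 9 tert-butyl (3R)-2,2-dimethyl-6-oxo-3-(prop-1-en-2-yl)hexanoate; 10 methyl diazoacetate
Product: 11 1-tert-butyl 8-methyl (3R)-2,2-dimethyl-6-oxo-3-(prop-1-en-2-yl)octanedioate
Conditions: SnCl2 (10 mol%), CH2Cl2, rt
Reagents that add atoms: none
Why: Roskamp homologation (addition of the diazoacetate to the aldehyde under mild Lewis acid catalysis, then 1,2-hydride shift with loss of N2) gives the β-keto ester; the weak Lewis acid should not trigger a carbonyl-ene closure onto the isopropenyl group.

Step 8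
Reactants: 11 1-tert-butyl 8-methyl (3R)-2,2-dimethyl-6-oxo-3-(prop-1-en-2-yl)octanedioate
Product: 13 (3R)-8-methoxy-2,2-dimethyl-6,8-dioxo-3-(prop-1-en-2-yl)octanoic acid, via trimethylsilyl ester 12 (not isolated)
Conditions: Me3SiOTf, 2,6-lutidine, CH2Cl2, 0 °C; then H2O
Reagents that add atoms: trimethylsilyl trifluoromethanesulfonate, C[Si](C)(C)OS(=O)(=O)C(F)(F)F (silyl group of 12 only)
Why: silyl-triflate-mediated cleavage of the tert-butyl ester (O-silylation, loss of 2-methylpropene, hydrolysis of the silyl ester) works without protic acid, so the isopropenyl group should not lactonise onto the acid and the methyl ester stays.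

Step 9
Reactants: 13 (3R)-8-methoxy-2,2-dimethyl-6,8-dioxo-3-(prop-1-en-2-yl)octanoic acid
Product: 15 methyl (6R)-9-diazo-7,7-dimethyl-3,8-dioxo-6-(prop-1-en-2-yl)nonanoate, via acid chloride 14 (not isolated)
Conditions: 1-chloro-N,N,2-trimethylprop-1-en-1-amine, CH2Cl2, 0 °C → rt; then CH2N2 (excess), Et2O, 0 °C
Reagents that add atoms: diazomethane, C=[N+]=[N-]; 1-chloro-N,N,2-trimethylprop-1-en-1-amine, CC(C)=C(Cl)N(C)C (chlorine of 14 only)
Why: neutral chloride transfer from the α-chloroenamine gives the acid chloride, and acylation of diazomethane (first stage of the Arndt–Eistert sequence) gives the diazomethyl ketone, a second equivalent of diazomethane taking up the HCl.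

Step 10
Reactants: 15 methyl (6R)-9-diazo-7,7-dimethyl-3,8-dioxo-6-(prop-1-en-2-yl)nonanoate
Product: 16 methyl (1R,4aR,8aS)-5,5,8a-trimethyl-2,6-dioxodecahydronaphthalene-1-carboxylate
Conditions: BF3·OEt2 (1.5 equiv), CH2Cl2/MeNO2 (4:1), −40 → 0 °C, slow addition of 15 at high dilution; aq. NaHCO3
Reagents that add atoms: none
Why: Proposed new method: BF3 should turn the oxygen-bound diazoketone of 15 into an α-keto electrophile at C2; the CH2 end (C1) of the C10=C1 isopropenyl group attacks it as N2 leaves, which forms the C1–C2 bond and closes ring A in the 6-endo mode (the 5-exo alternative would leave a primary cation), and the tertiary C10 cation is then alkylated by the enol carbon C9 of the β-keto ester, closing ring B as a six-membered ring through a chair-like transition state with the enol double bond inside the ring; the boron enolate left at C2–C3 is protonated on work-up. The closest known reaction types are the Lewis-acid-promoted α-diazoketone-initiated cation–olefin cyclisation and the cation–olefin cyclisation terminated by a β-keto ester, and the new elements are their union in one cascade and a 1,1-disubstituted alkene as the first π-nucleophile. C10 is controlled by C5: with the C5 side chain equatorial on the new ring A the enol should reach the cation face that makes the C9–C10 bond equatorial and the methyl group axial (trans fusion), and C9, being epimerisable, should settle with the ester equatorial. The step needs carbon rather than oxygen alkylation by the keto ester and capture of the cation before proton loss; O-alkylation at a tertiary centre and any collapse of the C2 enolate onto C10 to a cyclopropyl ketone should be reversible under the Lewis acid, and the six-membered intramolecular trap together with the C4 gem-dimethyl group favours the productive path.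

Step 11
Reactants: 16 methyl (1R,4aR,8aS)-5,5,8a-trimethyl-2,6-dioxodecahydronaphthalene-1-carboxylate
Product: 18 methyl (1R,4aR,6S,8aS)-6-hydroxy-5,5,8a-trimethyl-2-oxodecahydronaphthalene-1-carboxylate, via sodium enolate 17 (not isolated)
Conditions: NaH (1.05 equiv), THF, 0 °C; then LiAlH(OtBu)3 (1.5 equiv), 0 °C → rt; dilute aq. HCl
Reagents that add atoms: sodium hydride, [NaH] (sodium of 17 only)
Why: the β-keto ester is held as its sodium enolate, which is inert to hydride, so only the C3 ketone is reduced (chemoselective ketone reduction with an enolate as temporary protection), and the small alkoxyaluminium hydride should add along the axial α-face of the 4,4-dimethyl-3-ketone to give the equatorial 3β-alcohol (3S in drimane numbering).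

Step 12
Reactants: 18 methyl (1R,4aR,6S,8aS)-6-hydroxy-5,5,8a-trimethyl-2-oxodecahydronaphthalene-1-carboxylate
Product: 21 methyl (1R,4aR,6S,8aS)-6-hydroxy-5,5,8a-trimethyl-2-oxo-1,2,4a,5,6,7,8,8a-octahydronaphthalene-1-carboxylate, via selenide 19 (not isolated), via selenoxide 20 (not isolated)
Conditions: LiN(iPr)2 (3.2 equiv), THF, −78 → 0 °C; PhSeBr (1.1 equiv), −78 °C; then H2O2 (30% aq.), pyridine, CH2Cl2, 0 °C → rt
Reagents that add atoms: benzeneselenenyl bromide, Br[Se]c1ccccc1 (selenium group of 19 and 20 only); hydrogen peroxide, OO (oxygen of 20 only)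
Why: excess amide base gives the alkoxide and the β-keto ester dianion, whose γ-carbon (C7) is the most nucleophilic site and is selenenylated, and selenoxide syn-elimination can only remove a C6 hydrogen, so the C6=C7 enone should result.

Step 13
Reactants: 21 methyl (1R,4aR,6S,8aS)-6-hydroxy-5,5,8a-trimethyl-2-oxo-1,2,4a,5,6,7,8,8a-octahydronaphthalene-1-carboxylate
Product: 22 methyl (4aR,6S,8aS)-6-hydroxy-5,5,8a-trimethyl-2-{[(trifluoromethyl)sulfonyl]oxy}-4a,5,6,7,8,8a-hexahydronaphthalene-1-carboxylate
Conditions: NaH (1.05 equiv), THF, 0 °C; PhNTf2 (1.1 equiv), 0 °C → rt; aq. NH4Cl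
Reagents that add atoms: N-phenylbis(trifluoromethanesulfonimide), O=S(=O)(N(c1ccccc1)S(=O)(=O)C(F)(F)F)C(F)(F)F
Why: the doubly activated C9–H is far more acidic than the 3-hydroxyl, so one equivalent of base gives only the keto ester enolate, which is O-sulfonylated to the dienyl triflate (enol triflate formation).

Step 14
Reactants: 22 methyl (4aR,6S,8aS)-6-hydroxy-5,5,8a-trimethyl-2-{[(trifluoromethyl)sulfonyl]oxy}-4a,5,6,7,8,8a-hexahydronaphthalene-1-carboxylate
Product: 23 methyl (4aR,6S,8aS)-6-hydroxy-2,5,5,8a-tetramethyl-4a,5,6,7,8,8a-hexahydronaphthalene-1-carboxylate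
Conditions: trimethylboroxine, Pd(PPh3)4 (5 mol%), K2CO3, 1,4-dioxane, 90 °C
Reagents that add atoms: trimethylboroxine, CB1OB(C)OB(C)O1
Why: Suzuki–Miyaura cross-coupling of the alkenyl triflate with the methylboron reagent puts C12 on C8, and the free hydroxyl, the ester and the diene should be tolerated.

Step 15
Reactants: 23 methyl (4aR,6S,8aS)-6-hydroxy-2,5,5,8a-tetramethyl-4a,5,6,7,8,8a-hexahydronaphthalene-1-carboxylate
Product: 25 methyl (1S,4aR,6S,8aS)-6-hydroxy-5,5,8a-trimethyl-2-methylidene-1,2,4a,5,6,7,8,8a-octahydronaphthalene-1-carboxylate, via lithium dienolate 24 (not isolated)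
Conditions: LiN(iPr)2 (2.5 equiv), THF/DMPU, −78 °C; then AcOH (excess) in THF, −78 °C
Reagents that add atoms: lithium diisopropylamide, CC(C)[N-]C(C)C.[Li+] (lithium of 24 only)
Why: kinetic deprotonation of the γ-methyl group (C12, cis to the ester) gives the cross-conjugated dienolate, and kinetic α-protonation (deconjugative protonation of an extended enolate) should give the β,γ-unsaturated ester with the exocyclic C8=C12 bond, the proton reaching C9 from the α-face anti to the axial C10 methyl group, which sets C9.

Step 16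
Reactants: 25 methyl (1S,4aR,6S,8aS)-6-hydroxy-5,5,8a-trimethyl-2-methylidene-1,2,4a,5,6,7,8,8a-octahydronaphthalene-1-carboxylate
Product: 26 (2S,4aS,5S,8aR)-5-(hydroxymethyl)-1,1,4a-trimethyl-6-methylidene-1,2,3,4,4a,5,6,8a-octahydronaphthalen-2-ol
Conditions: LiAlH4, Et2O, 0 °C; aq. NaOH work-up
Reagents that add atoms: none
Why: hydride reduction of the ester gives the primary C11 alcohol; the unactivated diene and the stereocentres should be unaffected because reduction is faster than base-induced reconjugation.

Step 17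
Reactants: 26 (2S,4aS,5S,8aR)-5-(hydroxymethyl)-1,1,4a-trimethyl-6-methylidene-1,2,3,4,4a,5,6,8a-octahydronaphthalen-2-ol; 27 umbelliferone (7-hydroxy-2H-chromen-2-one)
Product: 28 7-{[(1S,4aR,6S,8aS)-6-hydroxy-5,5,8a-trimethyl-2-methylidene-1,2,4a,5,6,7,8,8a-octahydronaphthalen-1-yl]methoxy}-2H-chromen-2-one
Conditions: PPh3, DIAD, THF, 0 °C → rt
Reagents that add atoms: none
Why: Mitsunobu etherification, in which the acidic phenol is alkylated by the activated primary C11 alcohol while the secondary 3β-hydroxyl next to the gem-dimethyl group should not be activated at a useful rate; no stereocentre is involved.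

**Compound list**

1 | methacrolein (2-methylprop-2-enal) | CC(=C)C=O | starting material
2 | triethyl phosphonoacetate | CCOC(=O)CP(=O)(OCC)OCC | starting material
3 | ethyl (2E)-4-methylpenta-2,4-dienoate | CCOC(=O)/C=C/C(C)=C | intermediate
4 | (2E)-4-methylpenta-2,4-dien-1-ol | OC/C=C/C(C)=C | intermediate
5 | methyl (2E)-4-methylpenta-2,4-dien-1-yl carbonate | COC(=O)OC/C=C/C(C)=C | intermediate
6 | tert-butyl 2-methylpropanoate | CC(C)C(=O)OC(C)(C)C | starting material
7 | [(1-tert-butoxy-2-methylprop-1-en-1-yl)oxy]trimethylsilane | CC(C)=C(OC(C)(C)C)O[Si](C)(C)C | intermediate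
8 | tert-butyl (3R)-2,2-dimethyl-3-(prop-1-en-2-yl)pent-4-enoate | C=C[C@H](C(C)=C)C(C)(C)C(=O)OC(C)(C)C | intermediate
9 | tert-butyl (3R)-2,2-dimethyl-6-oxo-3-(prop-1-en-2-yl)hexanoate | O=CCC[C@H](C(C)=C)C(C)(C)C(=O)OC(C)(C)C | intermediate
10 | methyl diazoacetate | COC(=O)C=[N+]=[N-] | starting material
11 | 1-tert-butyl 8-methyl (3R)-2,2-dimethyl-6-oxo-3-(prop-1-en-2-yl)octanedioate | COC(=O)CC(=O)CC[C@H](C(C)=C)C(C)(C)C(=O)OC(C)(C)C | intermediate
12 | trimethylsilyl (3R)-8-methoxy-2,2-dimethyl-6,8-dioxo-3-(prop-1-en-2-yl)octanoate (formed in the flask) | COC(=O)CC(=O)CC[C@H](C(C)=C)C(C)(C)C(=O)O[Si](C)(C)C | intermediate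
13 | (3R)-8-methoxy-2,2-dimethyl-6,8-dioxo-3-(prop-1-en-2-yl)octanoic acid | COC(=O)CC(=O)CC[C@H](C(C)=C)C(C)(C)C(=O)O | intermediate
14 | methyl (6R)-8-chloro-7,7-dimethyl-3,8-dioxo-6-(prop-1-en-2-yl)octanoate (formed in the flask) | COC(=O)CC(=O)CC[C@H](C(C)=C)C(C)(C)C(=O)Cl | intermediate
15 | methyl (6R)-9-diazo-7,7-dimethyl-3,8-dioxo-6-(prop-1-en-2-yl)nonanoate | COC(=O)CC(=O)CC[C@H](C(C)=C)C(C)(C)C(=O)C=[N+]=[N-] | intermediate
16 | methyl (1R,4aR,8aS)-5,5,8a-trimethyl-2,6-dioxodecahydronaphthalene-1-carboxylate (trans-fused; ester equatorial) | O=C1CC[C@H]2C(C)(C)C(=O)CC[C@]2(C)[C@H]1C(=O)OC | intermediate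
17 | sodium (4aR,8aS)-1-(methoxycarbonyl)-5,5,8a-trimethyl-6-oxo-3,4,4a,5,6,7,8,8a-octahydronaphthalen-2-olate (formed in the flask) | [Na+].[O-]C1CC[C@H]2C(C)(C)C(=O)CC[C@]2(C)C=1C(=O)OC | intermediate
18 | methyl (1R,4aR,6S,8aS)-6-hydroxy-5,5,8a-trimethyl-2-oxodecahydronaphthalene-1-carboxylate | O=C1CC[C@H]2C(C)(C)[C@@H](O)CC[C@]2(C)[C@H]1C(=O)OC | intermediate
19 | methyl (1R,4aR,6S,8aS)-6-hydroxy-5,5,8a-trimethyl-2-oxo-3-(phenylselanyl)decahydronaphthalene-1-carboxylate (C3 epimers; formed in the flask) | O=C1C([Se]c3ccccc3)C[C@H]2C(C)(C)[C@@H](O)CC[C@]2(C)[C@H]1C(=O)OC | intermediate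
20 | methyl (1R,4aR,6S,8aS)-3-(benzeneseleninyl)-6-hydroxy-5,5,8a-trimethyl-2-oxodecahydronaphthalene-1-carboxylate (formed in the flask) | O=C1C([Se](=O)c3ccccc3)C[C@H]2C(C)(C)[C@@H](O)CC[C@]2(C)[C@H]1C(=O)OC | intermediate
21 | methyl (1R,4aR,6S,8aS)-6-hydroxy-5,5,8a-trimethyl-2-oxo-1,2,4a,5,6,7,8,8a-octahydronaphthalene-1-carboxylate | O=C1C=C[C@H]2C(C)(C)[C@@H](O)CC[C@]2(C)[C@H]1C(=O)OC | intermediate
22 | methyl (4aR,6S,8aS)-6-hydroxy-5,5,8a-trimethyl-2-{[(trifluoromethyl)sulfonyl]oxy}-4a,5,6,7,8,8a-hexahydronaphthalene-1-carboxylate | O=S(=O)(OC1C=C[C@H]2C(C)(C)[C@@H](O)CC[C@]2(C)C=1C(=O)OC)C(F)(F)F | intermediate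
23 | methyl (4aR,6S,8aS)-6-hydroxy-2,5,5,8a-tetramethyl-4a,5,6,7,8,8a-hexahydronaphthalene-1-carboxylate | CC1C=C[C@H]2C(C)(C)[C@@H](O)CC[C@]2(C)C=1C(=O)OC | intermediate
24 | dilithium (2S,4aS,8aR)-5-[methoxy(oxido)methylidene]-1,1,4a-trimethyl-6-methylidene-1,2,3,4,4a,5,6,8a-octahydronaphthalen-2-olate (formed in the flask) | [Li+].[Li+].C=C1C=C[C@H]2C(C)(C)[C@@H]([O-])CC[C@]2(C)C1=C([O-])OC | intermediate
25 | methyl (1S,4aR,6S,8aS)-6-hydroxy-5,5,8a-trimethyl-2-methylidene-1,2,4a,5,6,7,8,8a-octahydronaphthalene-1-carboxylate | C=C1C=C[C@H]2C(C)(C)[C@@H](O)CC[C@]2(C)[C@H]1C(=O)OC | intermediate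
26 | (2S,4aS,5S,8aR)-5-(hydroxymethyl)-1,1,4a-trimethyl-6-methylidene-1,2,3,4,4a,5,6,8a-octahydronaphthalen-2-ol | C=C1C=C[C@H]2C(C)(C)[C@@H](O)CC[C@]2(C)[C@H]1CO | intermediate
27 | umbelliferone (7-hydroxy-2H-chromen-2-one) | O=c1ccc2ccc(O)cc2o1 | starting material
28 | 7-{[(1S,4aR,6S,8aS)-6-hydroxy-5,5,8a-trimethyl-2-methylidene-1,2,4a,5,6,7,8,8a-octahydronaphthalen-1-yl]methoxy}-2H-chromen-2-one | C=C1C=C[C@H]2C(C)(C)[C@@H](O)CC[C@]2(C)[C@H]1COc1ccc2ccc(=O)oc2c1 | target

**Step count**

Total steps: 17. Longest linear sequence: 16 (steps 1–3 and 5–17; step 4 prepares the nucleophile for step 5).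

**Steps most likely to fail**

Step 10 (Proposed new method). Possible failures are proton loss from the tertiary C10 cation before ring B closes, capture of the cation through the enol oxygen, or closure to the cis-fused ring system. The fallback separates the two bond formations and uses known reaction types. It sets out from 15: Rh2(OAc)4-catalysed intramolecular cyclopropanation of the isopropenyl group by the diazoketone (CH2Cl2, rt) should give the cyclopropyl ketone methyl 3-oxo-5-[(2R)-1,3,3-trimethyl-4-oxobicyclo[3.1.0]hexan-2-yl]pentanoate F1, in which the C1–C2 bond is already made. Treatment of this compound with SnCl4 (CH2Cl2, −78 → 0 °C) should open the internal cyclopropane bond to the tertiary C10 cation (cyclopropyl-ketone-initiated cation–olefin type cyclisation), and the β-keto ester takes the cation as before. The fallback comes back to the route at 16.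

Step 15. Possible failures are protonation of the dienolate at C12 (return to 23), protonation of C9 from the β-face, or competing deprotonation at C5. The fallback replaces the dienolate protonation by an SE2' protodesilylation that fixes the position of the double bond. It sets out from 22: Kumada coupling with Me3SiCH2MgCl (Pd(PPh3)4, THF, rt) should give the allylsilane methyl (4aR,6S,8aS)-6-hydroxy-5,5,8a-trimethyl-2-[(trimethylsilyl)methyl]-4a,5,6,7,8,8a-hexahydronaphthalene-1-carboxylate F2. Reduction with iBu2AlH (CH2Cl2, −78 °C) gives (2S,4aS,8aR)-5-(hydroxymethyl)-1,1,4a-trimethyl-6-[(trimethylsilyl)methyl]-1,2,3,4,4a,8a-hexahydronaphthalen-2-ol F3. Protodesilylation with AcOH (CH2Cl2, 0 °C) should deliver the proton to C9 anti to the C10 methyl group and leave the exocyclic C8=C12 bond. The fallback comes back to the route at 26.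

Step 5. Possible failures are attack at the unsubstituted allyl terminus, slow turnover with the fully substituted nucleophile, or insufficient enantiocontrol. The fallback makes the same C4–C5 bond by a sigmatropic shift and resolves the product. It sets out from 4: acylation (isobutyryl chloride, pyridine) gives (2E)-4-methylpenta-2,4-dien-1-yl 2-methylpropanoate F4. Ireland–Claisen rearrangement (LiN(iPr)2, Me3SiCl, THF, −78 °C → rt) passes through the silyl ketene acetal {[(2E)-4-methylpenta-2,4-dien-1-yl]oxy}(2-methylprop-1-en-1-yl)oxy-trimethylsilane F5 and the silyl ester trimethylsilyl 2,2-dimethyl-3-(prop-1-en-2-yl)pent-4-enoate F6, and aqueous work-up gives racemic 2,2-dimethyl-3-(prop-1-en-2-yl)pent-4-enoic acid F7. Resolution by preparative chromatography on a chiral stationary phase gives (3R)-2,2-dimethyl-3-(prop-1-en-2-yl)pent-4-enoic acid F8. Esterification with N,N'-diisopropyl-O-tert-butylisourea (CH2Cl2, rt) comes back to the route at 8.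

Further compounds
F1 | step 10 | methyl 3-oxo-5-[(2R)-1,3,3-trimethyl-4-oxobicyclo[3.1.0]hexan-2-yl]pentanoate (mixture at the cyclopropane carbons) | COC(=O)CC(=O)CC[C@H]1C(C)(C)C(=O)C2CC12C
F2 | step 15 | methyl (4aR,6S,8aS)-6-hydroxy-5,5,8a-trimethyl-2-[(trimethylsilyl)methyl]-4a,5,6,7,8,8a-hexahydronaphthalene-1-carboxylate | C[Si](C)(C)CC1C=C[C@H]2C(C)(C)[C@@H](O)CC[C@]2(C)C=1C(=O)OC
F3 | step 15 | (2S,4aS,8aR)-5-(hydroxymethyl)-1,1,4a-trimethyl-6-[(trimethylsilyl)methyl]-1,2,3,4,4a,8a-hexahydronaphthalen-2-ol | C[Si](C)(C)CC1C=C[C@H]2C(C)(C)[C@@H](O)CC[C@]2(C)C=1CO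
F4 | step 5 | (2E)-4-methylpenta-2,4-dien-1-yl 2-methylpropanoate | CC(C)C(=O)OC/C=C/C(C)=C
F5 | step 5 | {[(2E)-4-methylpenta-2,4-dien-1-yl]oxy}(2-methylprop-1-en-1-yl)oxy-trimethylsilane | CC(C)=C(O[Si](C)(C)C)OC/C=C/C(C)=C
F6 | step 5 | trimethylsilyl 2,2-dimethyl-3-(prop-1-en-2-yl)pent-4-enoate (racemic) | C=CC(C(C)=C)C(C)(C)C(=O)O[Si](C)(C)C
F7 | step 5 | 2,2-dimethyl-3-(prop-1-en-2-yl)pent-4-enoic acid (racemic) | C=CC(C(C)=C)C(C)(C)C(=O)O
F8 | step 5 | (3R)-2,2-dimethyl-3-(prop-1-en-2-yl)pent-4-enoic acid | C=C[C@H](C(C)=C)C(C)(C)C(=O)O
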